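The plan disconnects both C–C bonds at the CH2–CH unit of the C8 side chain. C8 is the quaternary carbon of carbocyclic ring A, lying between the enol carbon C7 and C8a of pyran ring B; its prenyl group and its CH2–CH(isopropenyl)–CH2–alkenyl chain are both allyl groups at different stages. One nickel-catalysed three-component coupling puts the (E)-2-methylacrylate unit on the terminal carbon and isopropenyl on the internal carbon of one of two enantiotopic allyl groups, directed by the C7 enolate oxygen, and sets both stereocentres. The precursor is an achiral 8,8-diallyl chromene dienone, two steps from 2,4,6-trihydroxybenzophenone.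

Key step: step 3

Remark on numbering: ring atoms follow 2H-chromene numbering (O1, C2, C3, C4, C4a, C5 to C8, C8a), and CIP descriptors refer to the 7-hydroxy-5-oxo tautomer drawn in the SMILES.
Remark on reagents: allyl methyl carbonate, methyl (E)-3-iodo-2-methylacrylate, isopropenylboronic acid pinacol ester and 2-methylbut-2-ene are assumed to be purchased.
Remark on design: the chromene must be the 6-benzoyl isomer (benzoyl para to the pyran oxygen); the precursor enters the nickel step unprotected as its potassium enolate, an anionic vinylogous carboxylate that serves as directing group.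
Remark on the ligand: (S,S)-iPr-BiOX is (4S,4'S)-4,4'-diisopropyl-4,4',5,5'-tetrahydro-2,2'-bioxazole; its antipode is used if the first run gives the 8R series.

Step 1
Reactants: 1 2,4,6-trihydroxybenzophenone; 2 3-methylbut-2-enal
Product: 4 (5,7-dihydroxy-2,2-dimethyl-2H-chromen-6-yl)(phenyl)methanone, via quinone methide 3 (not isolated)
Conditions: 2 (1.1 equiv), ethylenediammonium diacetate (10 mol%), toluene, 110 °C
Reagents that add atoms: 3-methylbut-2-enal (2), CC(C)=CC=O
Why: Knoevenagel-type condensation of the enal at a free ring carbon gives quinone methide 3, and oxa-6π electrocyclisation through the oxygen para to the benzoyl group (the only flanking oxygen never engaged in the hydrogen bond to the ketone) closes the 2,2-dimethyl-2H-pyran ring B to give the 6-benzoyl chromene, the isomer from closure through an ortho oxygen being removed by chromatography and a second annulation being limited by the near-stoichiometric enal.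

Step 2
Reactants: 4 6-benzoyl chromene; 5 allyl methyl carbonate
Product: 7 gem-diallyl dienone 8,8-diallyl-6-benzoyl-7-hydroxy-2,2-dimethyl-2H-chromen-5(8H)-one, via monoallyl chromene 6 (not isolated)
Conditions: 5 (2.2 equiv), Pd(PPh3)4 (5 mol%), THF, 25 to 50 °C
Reagents that add atoms: allyl methyl carbonate (5), C=CCOC(=O)OC
Why: Tsuji–Trost allylation: zerovalent palladium ionises 5 to a π-allyl complex and methoxide, the phenoxide is C-allylated at C8, its only unsubstituted ring carbon, to give 6 and then again at the same carbon with loss of aromaticity, while any O-allyl ether is re-ionised and drained into the C-allylated, chelated enol of the β-triketone, whose low nucleophilicity stops further allylation; C8 becomes a quaternary carbon with two enantiotopic allyl groups and no stereocentre.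

Step 3
Reactants: 7 gem-diallyl dienone; 8 methyl (E)-3-iodo-2-methylacrylate; 9 isopropenylboronic acid pinacol ester
Product: 11 methyl (2E,5R)-5-{[(8S)-8-allyl-6-benzoyl-7-hydroxy-2,2-dimethyl-5-oxo-5,8-dihydro-2H-chromen-8-yl]methyl}-2,6-dimethylhepta-2,6-dienoate, via potassium enolate 10 (not isolated)
Conditions: K3PO4 (3 equiv), t-AmOH/THF, 25 °C; then Ni(cod)2 (10 mol%), (S,S)-iPr-BiOX (12 mol%), 8 (1.1 equiv), 9 (1.5 equiv, slow addition), 25 °C
Reagents that add atoms: methyl (E)-3-iodo-2-methylacrylate (8), COC(=O)/C(C)=C/I; isopropenylboronic acid pinacol ester (9), C=C(C)B1OC(C)(C)C(C)(C)O1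
Why: Proposed new method: zerovalent nickel bearing the bis(oxazoline) adds oxidatively to the C–I bond of 8 with retention of alkene geometry, the C7 enolate oxygen of 10 displaces iodide, and one allyl alkene inserts into the Ni–alkenyl bond so that the alkenyl group lands on the terminal carbon and nickel on the internal carbon of a six-membered oxanickelacycle (Ni–O–C7–C8–CH2–CH), after which base-assisted transmetalation with 9 and C(sp3)–C(sp2) reductive elimination place isopropenyl on that internal carbon. The closest known reaction type is the nickel-catalysed, carbonyl- or carboxylate-directed three-component 1,2-dicarbofunctionalisation of unactivated terminal alkenes with an organic halide and an organoboron reagent; not yet shown are a triketone enolate as directing group, the alkenyl/isopropenyl pairing and the choice between enantiotopic alkenes. No ring is closed. The C8 stereocentre is set by which of the two enantiotopic allyl groups reacts, a choice left to the chiral ligand, and the methine (C5 of the heptadienoate) is tied to it by the chair-like nickelacycle, in which the new CH2 substituent should sit equatorial and away from the axial spectator allyl group, an arrangement that corresponds to the (8S,5R)/(8R,5S) pair, so that the ligand antipode giving 8S is selected. The regiochemistry follows from the chelate, which also holds the alkylnickel back from β-hydride elimination, while insertion ahead of direct alkenyl–alkenyl Suzuki–Miyaura coupling and reaction of only one allyl group are served by the bound anionic oxygen, slow addition of 9 and near-stoichiometric 8. The chromene alkene and the new enoate are internal and undirected and should remain untouched.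

Step 4
Reactants: 11 allyl ester; 12 2-methylbut-2-ene
Product: 13 methyl (2E,5R)-5-{[(8S)-6-benzoyl-7-hydroxy-2,2-dimethyl-8-(3-methylbut-2-enyl)-5-oxo-5,8-dihydro-2H-chromen-8-yl]methyl}-2,6-dimethylhepta-2,6-dienoate
Conditions: second-generation Grubbs catalyst (5 mol%), 12 (co-solvent, large excess), CH2Cl2, 25 °C
Reagents that add atoms: 2-methylbut-2-ene (12), CC=C(C)C
Why: Olefin cross-metathesis: the monosubstituted allyl alkene is the only unhindered alkene and is capped by the solvent-level excess of 12 as the trisubstituted prenyl group with loss of propene, whereas the conjugated trisubstituted enoate, the chromene alkene beside the gem-dimethyl carbon and the α-branched isopropenyl group are far slower; the one competing path, ring closure of the allyl-derived ruthenium alkylidene onto isopropenyl, is held back by the excess of 12 and the low temperature, and no stereocentre is touched.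

Step 5
Reactants: 13 prenyl ester
Product: 15 (2E,5R)-5-{[(8S)-6-benzoyl-7-hydroxy-2,2-dimethyl-8-(3-methylbut-2-enyl)-5-oxo-5,8-dihydro-2H-chromen-8-yl]methyl}-2,6-dimethylhepta-2,6-dienoic acid, via dilithium salt 14 (not isolated)
Conditions: LiOH·H2O (6 equiv), THF/MeOH/H2O, 40 °C; then 1 M HCl to pH 3–4, 0 °C
Reagents that add atoms: lithium hydroxide, [Li+].[OH-]
Why: Saponification: under base ring A is a delocalised triketone enolate and therefore inert to hydroxide, so only the methyl ester is cleaved, the E-alkene and both stereocentres (neither is enolisable) are unaffected, and brief cold acidification avoids acid-promoted cyclisation of the prenyl group onto the enol.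

Compound list
1 | 2,4,6-trihydroxybenzophenone | O=C(c1ccccc1)c1c(O)cc(O)cc1O | starting material
2 | 3-methylbut-2-enal | CC(C)=CC=O | starting material
3 | 4-benzoyl-3,5-dihydroxy-6-(3-methylbut-2-enylidene)cyclohexa-2,4-dien-1-one (quinone methide) | O=C(c1ccccc1)C1=C(O)C(=CC=C(C)C)C(=O)C=C1O | intermediate
4 | (5,7-dihydroxy-2,2-dimethyl-2H-chromen-6-yl)(phenyl)methanone | O=C(c1ccccc1)c1c(O)cc2OC(C)(C)C=Cc2c1O | intermediate
5 | allyl methyl carbonate | C=CCOC(=O)OC | starting material
6 | (8-allyl-5,7-dihydroxy-2,2-dimethyl-2H-chromen-6-yl)(phenyl)methanone | C=CCc1c(O)c(C(=O)c2ccccc2)c(O)c2C=CC(C)(C)Oc12 | intermediate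
7 | 8,8-diallyl-6-benzoyl-7-hydroxy-2,2-dimethyl-2H-chromen-5(8H)-one | C=CCC1(CC=C)C(O)=C(C(=O)c2ccccc2)C(=O)C2=C1OC(C)(C)C=C2 | intermediate
8 | methyl (E)-3-iodo-2-methylacrylate | COC(=O)/C(C)=C/I | starting material
9 | isopropenylboronic acid pinacol ester | C=C(C)B1OC(C)(C)C(C)(C)O1 | starting material
10 | potassium enolate of 7 | C=CCC1(CC=C)C([O-])=C(C(=O)c2ccccc2)C(=O)C2=C1OC(C)(C)C=C2.[K+] | intermediate
11 | methyl (2E,5R)-5-{[(8S)-8-allyl-6-benzoyl-7-hydroxy-2,2-dimethyl-5-oxo-5,8-dihydro-2H-chromen-8-yl]methyl}-2,6-dimethylhepta-2,6-dienoate | C=C(C)[C@H](C/C=C(\C)C(=O)OC)C[C@@]1(CC=C)C(O)=C(C(=O)c2ccccc2)C(=O)C2=C1OC(C)(C)C=C2 | intermediate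
12 | 2-methylbut-2-ene | CC=C(C)C | starting material
13 | methyl (2E,5R)-5-{[(8S)-6-benzoyl-7-hydroxy-2,2-dimethyl-8-(3-methylbut-2-enyl)-5-oxo-5,8-dihydro-2H-chromen-8-yl]methyl}-2,6-dimethylhepta-2,6-dienoate | C=C(C)[C@H](C/C=C(\C)C(=O)OC)C[C@@]1(CC=C(C)C)C(O)=C(C(=O)c2ccccc2)C(=O)C2=C1OC(C)(C)C=C2 | intermediate
14 | dilithium carboxylate enolate of 15 | C=C(C)[C@H](C/C=C(\C)C(=O)[O-])C[C@@]1(CC=C(C)C)C([O-])=C(C(=O)c2ccccc2)C(=O)C2=C1OC(C)(C)C=C2.[Li+].[Li+] | intermediate
15 | (2E,5R)-5-{[(8S)-6-benzoyl-7-hydroxy-2,2-dimethyl-8-(3-methylbut-2-enyl)-5-oxo-5,8-dihydro-2H-chromen-8-yl]methyl}-2,6-dimethylhepta-2,6-dienoic acid | C=C(C)[C@H](C/C=C(\C)C(=O)O)C[C@@]1(CC=C(C)C)C(O)=C(C(=O)c2ccccc2)C(=O)C2=C1OC(C)(C)C=C2 | target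

Total step count: 5. Longest linear sequence: 5 steps (1 to 4 to 7 to 11 to 13 to 15).

Steps most likely to fail

Step 3 (bears the label). The process at risk is the ordering of events at nickel: direct coupling of 8 with 9 may outrun alkene insertion, β-hydride elimination may follow insertion, both allyl groups may react, or the ligand may discriminate poorly between the enantiotopic allyl groups and the alkene faces. The fallback uses known reactions only, leaves the route at 4 and rejoins it at 13, so that steps 2 to 4 are replaced. C8-prenylation of 4 (prenyl bromide, aqueous KOH, 0 °C) gives the 8-prenyl chromene F1. Asymmetric Tsuji–Trost dearomative allylation of F1 with methyl (E)-4-(methoxycarbonyloxy)but-2-enoate (Pd2(dba)3, N,N'-(cyclohexane-1,2-diyl)bis[2-(diphenylphosphino)benzamide], antipode chosen for 8R) sets C8 and gives the enoate F2. Reversible addition of the enol oxygen to this enoate should be drained by the next step. Hayashi–Miyaura conjugate addition of 9 ([Rh(cod)Cl]2, BINAP antipode chosen for 3S, KOH, dioxane/H2O) sets the methine and gives the ester F3. Reduction with i-Bu2AlH at −78 °C, the first equivalent being taken up by the acidic enol whose aluminium chelate resists hydride, gives the aldehyde F4. Wittig reaction of F4 with Ph3P=C(CH3)CO2CH3 forms the E-enoate 13.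

Step 4. The process at risk is ring-closing metathesis: the ruthenium alkylidene formed at the allyl group can close a six-membered ring onto the isopropenyl group faster than it is intercepted by 12. The fallback is meant for the case that step 3 itself works; it leaves the route at 4 and rejoins it at 13, with the prenyl group in place before isopropenyl exists. One equivalent of 5 under the conditions of step 2 is stopped at the monoallyl chromene 6, which is isolated. Asymmetric Tsuji–Trost dearomative prenylation of 6 with methyl 3-methylbut-2-enyl carbonate (Pd2(dba)3, the same bis(phosphinobenzamide) ligand, linear attack expected) gives the 8-allyl-8-prenyl dienone F5. The nickel conditions of step 3, applied to the single allyl group of F5, then give 13 directly; the coupling only has to choose the alkene face, and no metathesis is run.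

Step 1. The process at risk is the direction of the electrocyclisation: closure through an oxygen ortho to the benzoyl group would make the 8-benzoyl chromene the main product, and a second annulation may consume material. The fallback leaves the route at 1 and rejoins it at 4. Selective O-alkylation of the non-chelated 4-hydroxyl with 3-chloro-3-methylbut-1-yne (CuCl2 cat., DBU, MeCN, 0 °C) gives the aryl propargyl ether F6. A 6-endo hydroarylation catalysed by Ph3PAuNTf2 (monovalent gold, CH2Cl2, 25 °C) then forms the C4–C4a bond at either of the two equivalent ortho carbons, so the ether oxygen is the pyran oxygen by construction and only 4 can form.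

Further compounds
F1 | step 3 | (5,7-dihydroxy-2,2-dimethyl-8-(3-methylbut-2-enyl)-2H-chromen-6-yl)(phenyl)methanone | CC(C)=CCc1c(O)c(C(=O)c2ccccc2)c(O)c2C=CC(C)(C)Oc12
F2 | step 3 | methyl (2E)-4-[(8R)-6-benzoyl-7-hydroxy-2,2-dimethyl-8-(3-methylbut-2-enyl)-5-oxo-5,8-dihydro-2H-chromen-8-yl]but-2-enoate | COC(=O)/C=C/C[C@@]1(CC=C(C)C)C(O)=C(C(=O)c2ccccc2)C(=O)C2=C1OC(C)(C)C=C2
F3 | step 3 | methyl (3S)-3-{[(8S)-6-benzoyl-7-hydroxy-2,2-dimethyl-8-(3-methylbut-2-enyl)-5-oxo-5,8-dihydro-2H-chromen-8-yl]methyl}-4-methylpent-4-enoate | C=C(C)[C@H](CC(=O)OC)C[C@@]1(CC=C(C)C)C(O)=C(C(=O)c2ccccc2)C(=O)C2=C1OC(C)(C)C=C2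
F4 | step 3 | (3S)-3-{[(8S)-6-benzoyl-7-hydroxy-2,2-dimethyl-8-(3-methylbut-2-enyl)-5-oxo-5,8-dihydro-2H-chromen-8-yl]methyl}-4-methylpent-4-enal | C=C(C)[C@H](CC=O)C[C@@]1(CC=C(C)C)C(O)=C(C(=O)c2ccccc2)C(=O)C2=C1OC(C)(C)C=C2
F5 | step 4 | (8R)-8-allyl-6-benzoyl-7-hydroxy-2,2-dimethyl-8-(3-methylbut-2-enyl)-2H-chromen-5(8H)-one | C=CC[C@@]1(CC=C(C)C)C(O)=C(C(=O)c2ccccc2)C(=O)C2=C1OC(C)(C)C=C2
F6 | step 1 | {2,6-dihydroxy-4-[(2-methylbut-3-yn-2-yl)oxy]phenyl}(phenyl)methanone | C#CC(C)(C)Oc1cc(O)c(C(=O)c2ccccc2)c(O)c1
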